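**Retrosynthetic overview**

1. Core locants (bicyclo[3.3.1]nonane): C1 = C(OH) bridgehead, C2 = CH2, C3 = CHN, C4 = CHOH, C5 = CH bridgehead, C6 = CHOH, C7/C8 = oxirane, C9 = C=O. The amide is cut to (E)-7-oxododec-2-enoic acid (cross-metathesis) and the aminated core.
2. Ring 2 (C1–C9–C5–C6–C7–C8) is opened by retro-aldol at C5–C6 to a ring-1 cyclohexanone carrying a cis-epoxy aldehyde on C1; the oxirane comes from a syn C8-OH / C7-OMs pair (inversion at C7).
3. Ring 1 (C1–C2–C3–C4–C5–C9) is cut at C1–C2 and C9–C5 in one anionic [4+2] annulation. C9–C1–C8–C7–C6 is the C1–C5 chain of 2,3-O-isopropylidene-D-lyxono-1,4-lactone (nucleophilic at C1 as enolate, electrophilic at C9 as lactone carbonyl). C2–C3–C4–C5 is an L-serine-derived unit, electrophilic at C2 (cyclic sulfamidate) and nucleophilic at C5 (α-sulfonyl carbanion).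
4. Enabling feature: the C1(OH)–C9(=O) α-ketol lies between C2H2 and C5H, which are 1,4-related through C3(N)–C4(O). C1/C9 therefore map onto the α-carbon/carboxyl carbon of an α-hydroxy acid, and C6–C8 carry the oxygens of a pentonic acid, so ring 1 can be closed by alkylation plus Claisen acylation.
5. Order of ring formation: ring 1 (step 7), then the oxirane (step 13), then ring 2 (step 16).

Key step: step 7

Remark: D-lyxono-1,4-lactone is taken as a purchasable chiral-pool lactone (it is also the bromine-water oxidation product of D-lyxose); C1–C9 below always mean the core locants defined in line 1.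

**Route**

Step 1
Reactants: 1 tert-butyl (S)-4-formyl-2,2-dimethyloxazolidine-3-carboxylate; 2 methyl phenyl sulfone
Product: 3 tert-butyl (S)-4-[(S)-1-hydroxy-2-(phenylsulfonyl)ethyl]-2,2-dimethyloxazolidine-3-carboxylate
Conditions: 2, n-BuLi, THF, −78 °C; then 1, −78 °C; H2O
Reagents that add atoms: none
Why: Carbonyl addition of the α-sulfonyl carbanion PhSO2CH2Li to the α-amino aldehyde; Felkin–Anh (non-chelated) attack anti to the ring nitrogen should give mainly the anti amino alcohol, which is the C4 carbinol of the target (the minor syn epimer is removed by chromatography).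

Step 2
Reactants: 3 tert-butyl (S)-4-[(S)-1-hydroxy-2-(phenylsulfonyl)ethyl]-2,2-dimethyloxazolidine-3-carboxylate
Product: 4 tert-butyl (S)-4-[(S)-1-(tert-butyldimethylsilyloxy)-2-(phenylsulfonyl)ethyl]-2,2-dimethyloxazolidine-3-carboxylate
Conditions: TBSOTf, 2,6-lutidine, CH2Cl2, 0 °C
Reagents that add atoms: tert-butyldimethylsilyl triflate, CC(C)(C)[Si](C)(C)OS(=O)(=O)C(F)(F)F
Why: Silyl ether formation at the only free hydroxyl; it blocks C4–O during sulfamidate formation and makes it a poor leaving group β to the later carbanion.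

Step 3
Reactants: 4 tert-butyl (S)-4-[(S)-1-(tert-butyldimethylsilyloxy)-2-(phenylsulfonyl)ethyl]-2,2-dimethyloxazolidine-3-carboxylate
Product: 5 tert-butyl N-[(2S,3S)-3-(tert-butyldimethylsilyloxy)-1-hydroxy-4-(phenylsulfonyl)butan-2-yl]carbamate
Conditions: p-TsOH·H2O (cat.), MeOH, 0 °C → rt
Reagents that add atoms: none
Why: Acid-catalysed transacetalisation (methanolysis) of the N,O-isopropylidene aminal, which should be cleaved faster than the secondary silyl ether or the Boc group.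

Step 4
Reactants: 5 tert-butyl N-[(2S,3S)-3-(tert-butyldimethylsilyloxy)-1-hydroxy-4-(phenylsulfonyl)butan-2-yl]carbamate
Product: 7 tert-butyl (4S)-4-[(1S)-1-(tert-butyldimethylsilyloxy)-2-(phenylsulfonyl)ethyl]-1,2,3-oxathiazolidine-3-carboxylate 2,2-dioxide, via cyclic sulfamidite 6 (not isolated)
Conditions: SOCl2, Et3N, imidazole (cat.), CH2Cl2, −40 → 0 °C; then RuCl3·H2O (cat.), NaIO4, MeCN/H2O, 0 °C
Reagents that add atoms: thionyl chloride, O=S(Cl)Cl; sodium periodate, [Na+].[O-]I(=O)(=O)=O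
Why: Standard two-stage 1,2-cyclic sulfamidate synthesis from an N-Boc β-amino alcohol (cyclisation to the sulfamidite, then RuCl3/NaIO4 oxidation at sulfur); no stereocentre is touched and the primary CH2–O (C2) becomes a strong SN2 electrophile.

Step 5
Reactants: 8 D-lyxono-1,4-lactone
Product: 9 2,3-O-isopropylidene-D-lyxono-1,4-lactone
Conditions: 2,2-dimethoxypropane, acetone, p-TsOH (cat.), rt
Reagents that add atoms: 2,2-dimethoxypropane, COC(C)(C)OC
Why: Thermodynamic acetonide formation on the cis-2,3-diol of the γ-lactone (cis-fused dioxolane), leaving the primary hydroxyl free.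

Step 6
Reactants: 9 2,3-O-isopropylidene-D-lyxono-1,4-lactone
Product: 10 5-O-(tert-butyldiphenylsilyl)-2,3-O-isopropylidene-D-lyxono-1,4-lactone
Conditions: TBDPSCl, imidazole, DMF, 0 °C → rt
Reagents that add atoms: tert-butyl(chloro)diphenylsilane, CC(C)(C)[Si](Cl)(c1ccccc1)c1ccccc1
Why: Silylation of the primary hydroxyl (future C6–O) with a group that should survive strong base and aqueous CF3CO2H.

Step 7
Reactants: 10 5-O-(tert-butyldiphenylsilyl)-2,3-O-isopropylidene-D-lyxono-1,4-lactone; 7 tert-butyl (4S)-4-[(1S)-1-(tert-butyldimethylsilyloxy)-2-(phenylsulfonyl)ethyl]-1,2,3-oxathiazolidine-3-carboxylate 2,2-dioxide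
Product: 14 tert-butyl N-[(4S,5S,8S,9S)-8-(tert-butyldimethylsilyloxy)-4-[(1R)-2-(tert-butyldiphenylsilyloxy)-1-(methylsulfonyloxy)ethyl]-2,2-dimethyl-6-oxo-7-(phenylsulfonyl)-1,3-dioxaspiro[4.5]decan-9-yl]carbamate (epimers at the sulfonyl carbon), via lithium enolate 11 (not isolated), via lithium N-sulfonate 12 (not isolated), via trilithium alkoxide enolate 13 (not isolated)
Conditions: 10, LiN(SiMe3)2 (1.05 equiv), THF, −78 °C; 7, THF/DMPU, −78 → −40 °C; LiN(i-Pr)2 (2.2 equiv), −78 → −40 °C; Ms2O (2 equiv), −78 °C; 10% aq. citric acid, rt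
Reagents that add atoms: methanesulfonic anhydride, CS(=O)(=O)OS(C)(=O)=O
Why: LiN(SiMe3)2 should convert lactone 10 into enolate 11, which opens sulfamidate 7 at its primary CH2–O carbon (SN2) to form C1–C2 in 12; LiN(i-Pr)2 then deprotonates the only acidic site left, the CH2 next to the sulfone, and this carbanion adds to the lactone carbonyl and expels the ring oxygen as the C7 alkoxide (C9–C5 bond, 13), which Ms2O traps before the acidic work-up hydrolyses the N-sulfonate. The closest known reaction types are the alkylation of ester and lactone enolates with 1,2-cyclic sulfamidates and the Claisen-type acylation of α-sulfonyl carbanions by lactones (the route to β-keto sulfones and to ketoses from aldonolactones); together they form an anionic [4+2] annulation of the Michael–Claisen (dimedone) family. Ring 1 closes in the 6-exo-trig mode, the carbanion attacking the lactone C=O that is exocyclic to the forming ring, after which the lactone C–O bond breaks. The one new stereocentre that is kept, quaternary C1, is controlled by the cis-fused bicyclic enolate: the electrophile can enter only on the convex face, anti to the dioxolane ring and to the C7 side chain, so the C1 oxygen stays cis to the C8 oxygen; C3 and C4 come unchanged from 7, and the sulfonyl-bearing C5 is left uncontrolled because step 8 erases it. The step needs C-alkylation at carbon rather than attack at sulfur or at the carbamate, no β-elimination of the C8 oxygen from 11 (its C–O bond lies near the nodal plane of the enolate in the cis-fused bicycle and the temperature is kept low), acylation by the lactone rather than by the N-carbamate (six-ring attack on the more electrophilic acylal-like lactone), and mesylation of a single oxygen (the C7 alkoxide is the only alkoxide, the ketone being masked as its stabilised enolate).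

Step 8
Reactants: 14 tert-butyl N-[(4S,5S,8S,9S)-8-(tert-butyldimethylsilyloxy)-4-[(1R)-2-(tert-butyldiphenylsilyloxy)-1-(methylsulfonyloxy)ethyl]-2,2-dimethyl-6-oxo-7-(phenylsulfonyl)-1,3-dioxaspiro[4.5]decan-9-yl]carbamate
Product: 15 tert-butyl N-[(4S,5S,8R,9S)-8-(tert-butyldimethylsilyloxy)-4-[(1R)-2-(tert-butyldiphenylsilyloxy)-1-(methylsulfonyloxy)ethyl]-2,2-dimethyl-6-oxo-1,3-dioxaspiro[4.5]decan-9-yl]carbamate
Conditions: Al(Hg), THF/H2O (9:1), 0 °C → rt
Reagents that add atoms: none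
Why: Reductive desulfonylation of a β-keto sulfone by aluminium amalgam (electron transfer, loss of benzenesulfinate, protonation of the enol); the mesylate, silyl ethers, carbamate and the α-alkoxy ketone C–O bond should survive, and the uncontrolled sulfonyl stereocentre disappears.

Step 9
Reactants: 15 tert-butyl N-[(4S,5S,8R,9S)-8-(tert-butyldimethylsilyloxy)-4-[(1R)-2-(tert-butyldiphenylsilyloxy)-1-(methylsulfonyloxy)ethyl]-2,2-dimethyl-6-oxo-1,3-dioxaspiro[4.5]decan-9-yl]carbamate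
Product: 16 (2S,4S,5R)-4-amino-2-[(1S,2R)-3-(tert-butyldiphenylsilyloxy)-1-hydroxy-2-(methylsulfonyloxy)propyl]-2,5-dihydroxycyclohexan-1-one trifluoroacetate salt
Conditions: CF3CO2H/CH2Cl2/H2O (10:10:1), 0 °C → rt; evaporation
Reagents that add atoms: trifluoroacetic acid (counter-ion), OC(=O)C(F)(F)F
Why: One acidolysis removes the Boc group, the secondary TBS ether and the spiro-acetonide (acetal hydrolysis), while the primary TBDPS ether and the mesylate should survive; all acid-labile groups are thus cleared before the oxirane exists, and the amine stays protonated so that it cannot displace the mesylate.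

Step 10
Reactants: 17 hex-5-enenitrile; 18 pentylmagnesium bromide
Product: 20 undec-1-en-6-one, via bromomagnesium ketiminate 19 (not isolated)
Conditions: 18 (CH3(CH2)4MgBr), Et2O, 0 °C → reflux; then 2 M aq. HCl, rt
Reagents that add atoms: water, O
Why: Grignard addition to a nitrile stops at the N-magnesio ketimine, which is hydrolysed to the ketone on acidic work-up.

Step 11
Reactants: 20 undec-1-en-6-one; 21 acrylic acid
Product: 22 (E)-7-oxododec-2-enoic acid
Conditions: 21 (3 equiv), second-generation Grubbs catalyst [(H2IMes)(PCy3)Cl2Ru=CHPh] (cat.), CH2Cl2, 40 °C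
Reagents that add atoms: none
Why: Olefin cross-metathesis of a terminal alkene with acrylic acid, which should give the conjugated acid with E geometry under thermodynamic control.

Step 12
Reactants: 16 (2S,4S,5R)-4-amino-2-[(1S,2R)-3-(tert-butyldiphenylsilyloxy)-1-hydroxy-2-(methylsulfonyloxy)propyl]-2,5-dihydroxycyclohexan-1-one trifluoroacetate salt; 22 (E)-7-oxododec-2-enoic acid
Product: 23 (E)-N-[(1S,2R,5S)-5-[(1S,2R)-3-(tert-butyldiphenylsilyloxy)-1-hydroxy-2-(methylsulfonyloxy)propyl]-2,5-dihydroxy-4-oxocyclohexyl]-7-oxododec-2-enamide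
Conditions: 22, EDC·HCl, HOBt, CH2Cl2/DMF, 0 °C; then 16, i-Pr2NEt, 0 °C → rt
Reagents that add atoms: none
Why: Carbodiimide/HOBt amide coupling; the pre-formed active ester should acylate the amine far faster than the hydroxyl groups, and capping nitrogen before the oxirane is formed prevents intramolecular aminolysis.

Step 13
Reactants: 23 (E)-N-[(1S,2R,5S)-5-[(1S,2R)-3-(tert-butyldiphenylsilyloxy)-1-hydroxy-2-(methylsulfonyloxy)propyl]-2,5-dihydroxy-4-oxocyclohexyl]-7-oxododec-2-enamide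
Product: 24 (E)-N-[(1S,2R,5S)-5-[(2S,3S)-3-[(tert-butyldiphenylsilyloxy)methyl]oxiran-2-yl]-2,5-dihydroxy-4-oxocyclohexyl]-7-oxododec-2-enamide
Conditions: K2CO3, MeOH, 0 °C, short reaction time
Reagents that add atoms: none
Why: Intramolecular Williamson etherification (3-exo-tet): the C8 alkoxide displaces the C7 mesylate with inversion, giving the cis-oxirane whose oxygen is the original C8 oxygen on the face of the C1 hydroxyl; the short time at 0 °C is meant to outrun Payne-type migration to the tertiary C1 alkoxide.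

Step 14
Reactants: 24 (E)-N-[(1S,2R,5S)-5-[(2S,3S)-3-[(tert-butyldiphenylsilyloxy)methyl]oxiran-2-yl]-2,5-dihydroxy-4-oxocyclohexyl]-7-oxododec-2-enamide
Product: 25 (E)-N-[(1S,2R,5S)-2,5-dihydroxy-5-[(2S,3S)-3-(hydroxymethyl)oxiran-2-yl]-4-oxocyclohexyl]-7-oxododec-2-enamide
Conditions: Bu4NF, AcOH (1:1), THF, 0 °C → rt
Reagents that add atoms: none
Why: Fluoride desilylation of the primary silyl ether, buffered with acetic acid so that the liberated epoxy alcohol should not undergo Payne rearrangement or base-induced cleavage.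

Step 15
Reactants: 25 (E)-N-[(1S,2R,5S)-2,5-dihydroxy-5-[(2S,3S)-3-(hydroxymethyl)oxiran-2-yl]-4-oxocyclohexyl]-7-oxododec-2-enamide
Product: 26 (E)-N-[(1S,2R,5S)-5-[(2S,3R)-3-formyloxiran-2-yl]-2,5-dihydroxy-4-oxocyclohexyl]-7-oxododec-2-enamide
Conditions: TEMPO (cat.), PhI(OAc)2, CH2Cl2, rt
Reagents that add atoms: none
Why: Oxoammonium (TEMPO/PhI(OAc)2) oxidation, selective for the primary alcohol over the secondary C4 and tertiary C1 hydroxyls; the resulting α,β-epoxy aldehyde cannot enolise.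

Step 16
Reactants: 26 (E)-N-[(1S,2R,5S)-5-[(2S,3R)-3-formyloxiran-2-yl]-2,5-dihydroxy-4-oxocyclohexyl]-7-oxododec-2-enamide
Product: 27 (E)-N-[(1S,3S,4R,5S,6S,7S,8S)-7,8-epoxy-1,4,6-trihydroxy-9-oxobicyclo[3.3.1]nonan-3-yl]-7-oxododec-2-enamide
Conditions: LiCl, DBU (0.3 equiv), THF, 0 °C → rt
Reagents that add atoms: none
Why: Intramolecular aldol addition (6-exo-trig, soft enolisation): only C5 of the C9 ketone can enolise productively (C1 is quaternary and the aldehyde α-carbon is an oxirane carbon), the tether fixes C5 from C1, and a lithium-chelated closed (Zimmerman–Traxler-type) transition state should place the C6 hydroxyl on the side of the C9 carbonyl (axial on ring 2, cis to the oxirane), which is also the thermodynamically preferred epimer because an equatorial C6 substituent would clash with H-4; the bridgehead ketol can no longer enolise and so should not dehydrate.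

**Compound list**

1 | tert-butyl (S)-4-formyl-2,2-dimethyloxazolidine-3-carboxylate | CC1(C)OC[C@@H](C=O)N1C(=O)OC(C)(C)C | starting material
2 | methyl phenyl sulfone | CS(=O)(=O)c1ccccc1 | starting material
3 | tert-butyl (S)-4-[(S)-1-hydroxy-2-(phenylsulfonyl)ethyl]-2,2-dimethyloxazolidine-3-carboxylate | CC1(C)OC[C@@H]([C@H](O)CS(=O)(=O)c2ccccc2)N1C(=O)OC(C)(C)C | intermediate
4 | tert-butyl (S)-4-[(S)-1-(tert-butyldimethylsilyloxy)-2-(phenylsulfonyl)ethyl]-2,2-dimethyloxazolidine-3-carboxylate | CC1(C)OC[C@@H]([C@H](O[Si](C)(C)C(C)(C)C)CS(=O)(=O)c2ccccc2)N1C(=O)OC(C)(C)C | intermediate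
5 | tert-butyl N-[(2S,3S)-3-(tert-butyldimethylsilyloxy)-1-hydroxy-4-(phenylsulfonyl)butan-2-yl]carbamate | OC[C@H](NC(=O)OC(C)(C)C)[C@H](O[Si](C)(C)C(C)(C)C)CS(=O)(=O)c1ccccc1 | intermediate
6 | tert-butyl (4S)-4-[(1S)-1-(tert-butyldimethylsilyloxy)-2-(phenylsulfonyl)ethyl]-1,2,3-oxathiazolidine-3-carboxylate 2-oxide (both sulfur epimers) | O=S1OC[C@@H]([C@H](O[Si](C)(C)C(C)(C)C)CS(=O)(=O)c2ccccc2)N1C(=O)OC(C)(C)C | intermediate (not isolated)
7 | tert-butyl (4S)-4-[(1S)-1-(tert-butyldimethylsilyloxy)-2-(phenylsulfonyl)ethyl]-1,2,3-oxathiazolidine-3-carboxylate 2,2-dioxide | O=S1(=O)OC[C@@H]([C@H](O[Si](C)(C)C(C)(C)C)CS(=O)(=O)c2ccccc2)N1C(=O)OC(C)(C)C | intermediate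
8 | D-lyxono-1,4-lactone | O=C1O[C@H](CO)[C@H](O)[C@@H]1O | starting material
9 | 2,3-O-isopropylidene-D-lyxono-1,4-lactone | O=C1O[C@H](CO)[C@@H]2OC(C)(C)O[C@H]12 | intermediate
10 | 5-O-(tert-butyldiphenylsilyl)-2,3-O-isopropylidene-D-lyxono-1,4-lactone | O=C1O[C@H](CO[Si](c3ccccc3)(c3ccccc3)C(C)(C)C)[C@@H]2OC(C)(C)O[C@H]12 | intermediate
11 | lithium enolate of 10 (deprotonated at the lactone α-carbon, future C1) | [Li+].[O-]C1=C2OC(C)(C)O[C@H]2[C@@H](CO[Si](c3ccccc3)(c3ccccc3)C(C)(C)C)O1 | intermediate (not isolated)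
12 | 2-C-[(2S,3S)-2-[(tert-butoxycarbonyl)(sulfonato)amino]-3-(tert-butyldimethylsilyloxy)-4-(phenylsulfonyl)butyl]-5-O-(tert-butyldiphenylsilyl)-2,3-O-isopropylidene-D-lyxono-1,4-lactone, lithium salt | O=C1O[C@H](CO[Si](c3ccccc3)(c3ccccc3)C(C)(C)C)[C@@H]2OC(C)(C)O[C@]12C[C@H](N(C(=O)OC(C)(C)C)S(=O)(=O)[O-])[C@H](O[Si](C)(C)C(C)(C)C)CS(=O)(=O)c1ccccc1.[Li+] | intermediate (not isolated)
13 | trilithium salt of the ring-1 β-keto sulfone (enolate, C7 alkoxide, N-sulfonate) | [Li+].[Li+].[Li+].[O-]C1=C(S(=O)(=O)c2ccccc2)[C@@H](O[Si](C)(C)C(C)(C)C)[C@@H](N(C(=O)OC(C)(C)C)S(=O)(=O)[O-])C[C@@]13OC(C)(C)O[C@H]3[C@H]([O-])CO[Si](c4ccccc4)(c4ccccc4)C(C)(C)C | intermediate (not isolated)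
14 | tert-butyl N-[(4S,5S,8S,9S)-8-(tert-butyldimethylsilyloxy)-4-[(1R)-2-(tert-butyldiphenylsilyloxy)-1-(methylsulfonyloxy)ethyl]-2,2-dimethyl-6-oxo-7-(phenylsulfonyl)-1,3-dioxaspiro[4.5]decan-9-yl]carbamate (epimers at the sulfonyl carbon) | O=C1C(S(=O)(=O)c2ccccc2)[C@@H](O[Si](C)(C)C(C)(C)C)[C@@H](NC(=O)OC(C)(C)C)C[C@@]13OC(C)(C)O[C@H]3[C@H](OS(C)(=O)=O)CO[Si](c4ccccc4)(c4ccccc4)C(C)(C)C | intermediate
15 | tert-butyl N-[(4S,5S,8R,9S)-8-(tert-butyldimethylsilyloxy)-4-[(1R)-2-(tert-butyldiphenylsilyloxy)-1-(methylsulfonyloxy)ethyl]-2,2-dimethyl-6-oxo-1,3-dioxaspiro[4.5]decan-9-yl]carbamate | O=C1C[C@@H](O[Si](C)(C)C(C)(C)C)[C@@H](NC(=O)OC(C)(C)C)C[C@@]13OC(C)(C)O[C@H]3[C@H](OS(C)(=O)=O)CO[Si](c4ccccc4)(c4ccccc4)C(C)(C)C | intermediate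
16 | (2S,4S,5R)-4-amino-2-[(1S,2R)-3-(tert-butyldiphenylsilyloxy)-1-hydroxy-2-(methylsulfonyloxy)propyl]-2,5-dihydroxycyclohexan-1-one trifluoroacetate salt | O=C1C[C@@H](O)[C@@H]([NH3+])C[C@]1(O)[C@@H](O)[C@H](OS(C)(=O)=O)CO[Si](c2ccccc2)(c2ccccc2)C(C)(C)C.[O-]C(=O)C(F)(F)F | intermediate
17 | hex-5-enenitrile | C=CCCCC#N | starting material
18 | pentylmagnesium bromide | CCCCC[Mg]Br | starting material
19 | N-(bromomagnesio)undec-1-en-6-imine | C=CCCCC(CCCCC)=N[Mg]Br | intermediate (not isolated)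
20 | undec-1-en-6-one | C=CCCCC(=O)CCCCC | intermediate
21 | acrylic acid | C=CC(=O)O | starting material
22 | (E)-7-oxododec-2-enoic acid | CCCCCC(=O)CCC/C=C/C(=O)O | intermediate
23 | (E)-N-[(1S,2R,5S)-5-[(1S,2R)-3-(tert-butyldiphenylsilyloxy)-1-hydroxy-2-(methylsulfonyloxy)propyl]-2,5-dihydroxy-4-oxocyclohexyl]-7-oxododec-2-enamide | CCCCCC(=O)CCC/C=C/C(=O)N[C@H]1C[C@](O)([C@@H](O)[C@H](OS(C)(=O)=O)CO[Si](c2ccccc2)(c2ccccc2)C(C)(C)C)C(=O)C[C@H]1O | intermediate
24 | (E)-N-[(1S,2R,5S)-5-[(2S,3S)-3-[(tert-butyldiphenylsilyloxy)methyl]oxiran-2-yl]-2,5-dihydroxy-4-oxocyclohexyl]-7-oxododec-2-enamide | CCCCCC(=O)CCC/C=C/C(=O)N[C@H]1C[C@](O)([C@H]2O[C@H]2CO[Si](c3ccccc3)(c3ccccc3)C(C)(C)C)C(=O)C[C@H]1O | intermediate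
25 | (E)-N-[(1S,2R,5S)-2,5-dihydroxy-5-[(2S,3S)-3-(hydroxymethyl)oxiran-2-yl]-4-oxocyclohexyl]-7-oxododec-2-enamide | CCCCCC(=O)CCC/C=C/C(=O)N[C@H]1C[C@](O)([C@H]2O[C@H]2CO)C(=O)C[C@H]1O | intermediate
26 | (E)-N-[(1S,2R,5S)-5-[(2S,3R)-3-formyloxiran-2-yl]-2,5-dihydroxy-4-oxocyclohexyl]-7-oxododec-2-enamide | CCCCCC(=O)CCC/C=C/C(=O)N[C@H]1C[C@](O)([C@H]2O[C@H]2C=O)C(=O)C[C@H]1O | intermediate
27 | (E)-N-[(1S,3S,4R,5S,6S,7S,8S)-7,8-epoxy-1,4,6-trihydroxy-9-oxobicyclo[3.3.1]nonan-3-yl]-7-oxododec-2-enamide | CCCCCC(=O)CCC/C=C/C(=O)N[C@H]1C[C@@]2(O)C(=O)[C@H]([C@H](O)[C@@H]3O[C@@H]32)[C@H]1O | target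

**Totals**

Total step count: 16.
Longest linear sequence: 12 steps (steps 1–4, 7–9 and 12–16; 1 → 3 → 4 → 5 → 7 → 14 → 15 → 16 → 23 → 24 → 25 → 26 → 27).

**Steps most likely to fail, with fallbacks**

Step 7. The lactone enolate may lose the C8 acetal oxygen by β-elimination before it is alkylated, SN2 at the branched CH2 of the sulfamidate may be slow, and the sulfonyl carbanion may attack the N-carbamate or lose silanolate instead of acylating. The fallback replaces the alkylation by an aldol addition and a deoxygenation; it sets out from 5 and 10 and returns at 14. Alcohol 5 is oxidised with Dess–Martin periodinane to tert-butyl N-[(2R,3S)-3-(tert-butyldimethylsilyloxy)-1-oxo-4-(phenylsulfonyl)butan-2-yl]carbamate F1. Enolate 11 (excess, −78 °C) adds to F1 in an aldol reaction, which is faster than alkylation at that temperature, to give the 2-C-(1-hydroxyalkyl) lactone F2 as a carbinol mixture. F2 is converted with PhOC(S)Cl, pyridine and DMAP into its O-phenyl thionocarbonate F3, and Barton–McCombie deoxygenation (Bu3SnH, AIBN, toluene, 80 °C) gives the 2-C-alkyl lactone carbamate F4, the N-protonated counterpart of 12. LiN(i-Pr)2 (3.3 equiv, which also deprotonates the carbamate N–H and so protects it from the carbanion) and then Ms2O convert F4 into 14.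

Step 16. Under enolising conditions the open-chain ketone may lose the C4 hydroxyl (E1cB), the side-chain ketone may compete for the aldehyde, the oxirane may migrate, or C6 may form with poor facial selectivity. The fallback closes ring 2 before N-acylation, on a carbamate that has a single ketone and with a stoichiometric lithium enolate; it sets out from 16 and returns at 27. Salt 16 is N-protected with allyl N-succinimidyl carbonate and NaHCO3 to give the allyl carbamate F5. K2CO3 in MeOH closes the oxirane to F6, Bu4NF/AcOH gives the primary alcohol F7, and TEMPO/PhI(OAc)2 gives the epoxy aldehyde F8. LiN(SiMe3)2 (3.2 equiv, THF, −78 °C) forms the alkoxide/enolate, which closes ring 2 through a chelated aldol to the bicyclic allyl carbamate F9. Pd(PPh3)4 with dimedone frees the amine F10, and EDC/HOBt coupling of F10 with 22 gives 27.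

Step 1. The sulfonyl carbanion may add with poor facial selectivity (Felkin against chelated attack), leaving a mixture at the future C4 that is hard to separate. The fallback is oxidation followed by reagent-controlled reduction; it sets out from the epimer mixture of 3 and returns at 3. Dess–Martin oxidation gives tert-butyl (S)-2,2-dimethyl-4-[2-(phenylsulfonyl)acetyl]oxazolidine-3-carboxylate F11. Corey–Bakshi–Shibata reduction (2-methyl-CBS-oxazaborolidine, BH3·SMe2, THF, −20 °C) then returns 3; the catalyst enantiomer is chosen to deliver the (S)-carbinol, and with the (S)-catalyst the oxazolidine ring is expected to act as the large group.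

**Further compounds**

F1 | step 7 | tert-butyl N-[(2R,3S)-3-(tert-butyldimethylsilyloxy)-1-oxo-4-(phenylsulfonyl)butan-2-yl]carbamate | O=C[C@H](NC(=O)OC(C)(C)C)[C@H](O[Si](C)(C)C(C)(C)C)CS(=O)(=O)c1ccccc1
F2 | step 7 | 2-C-[2-(tert-butoxycarbonylamino)-3-(tert-butyldimethylsilyloxy)-1-hydroxy-4-(phenylsulfonyl)butyl]-5-O-(tert-butyldiphenylsilyl)-2,3-O-isopropylidene-D-lyxono-1,4-lactone (amino and silyloxy carbons as in 5; carbinol epimers) | O=C1O[C@H](CO[Si](c3ccccc3)(c3ccccc3)C(C)(C)C)[C@@H]2OC(C)(C)O[C@]12C(O)[C@H](NC(=O)OC(C)(C)C)[C@H](O[Si](C)(C)C(C)(C)C)CS(=O)(=O)c1ccccc1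
F3 | step 7 | O-phenyl thionocarbonate of F2 | O=C1O[C@H](CO[Si](c3ccccc3)(c3ccccc3)C(C)(C)C)[C@@H]2OC(C)(C)O[C@]12C(OC(=S)Oc1ccccc1)[C@H](NC(=O)OC(C)(C)C)[C@H](O[Si](C)(C)C(C)(C)C)CS(=O)(=O)c1ccccc1
F4 | step 7 | 2-C-[(2S,3S)-2-(tert-butoxycarbonylamino)-3-(tert-butyldimethylsilyloxy)-4-(phenylsulfonyl)butyl]-5-O-(tert-butyldiphenylsilyl)-2,3-O-isopropylidene-D-lyxono-1,4-lactone | O=C1O[C@H](CO[Si](c3ccccc3)(c3ccccc3)C(C)(C)C)[C@@H]2OC(C)(C)O[C@]12C[C@H](NC(=O)OC(C)(C)C)[C@H](O[Si](C)(C)C(C)(C)C)CS(=O)(=O)c1ccccc1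
F5 | step 16 | prop-2-enyl N-[(1S,2R,5S)-5-[(1S,2R)-3-(tert-butyldiphenylsilyloxy)-1-hydroxy-2-(methylsulfonyloxy)propyl]-2,5-dihydroxy-4-oxocyclohexyl]carbamate | C=CCOC(=O)N[C@H]1C[C@](O)([C@@H](O)[C@H](OS(C)(=O)=O)CO[Si](c2ccccc2)(c2ccccc2)C(C)(C)C)C(=O)C[C@H]1O
F6 | step 16 | prop-2-enyl N-[(1S,2R,5S)-5-[(2S,3S)-3-[(tert-butyldiphenylsilyloxy)methyl]oxiran-2-yl]-2,5-dihydroxy-4-oxocyclohexyl]carbamate | C=CCOC(=O)N[C@H]1C[C@](O)([C@H]2O[C@H]2CO[Si](c3ccccc3)(c3ccccc3)C(C)(C)C)C(=O)C[C@H]1O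
F7 | step 16 | prop-2-enyl N-[(1S,2R,5S)-2,5-dihydroxy-5-[(2S,3S)-3-(hydroxymethyl)oxiran-2-yl]-4-oxocyclohexyl]carbamate | C=CCOC(=O)N[C@H]1C[C@](O)([C@H]2O[C@H]2CO)C(=O)C[C@H]1O
F8 | step 16 | prop-2-enyl N-[(1S,2R,5S)-5-[(2S,3R)-3-formyloxiran-2-yl]-2,5-dihydroxy-4-oxocyclohexyl]carbamate | C=CCOC(=O)N[C@H]1C[C@](O)([C@H]2O[C@H]2C=O)C(=O)C[C@H]1O
F9 | step 16 | prop-2-enyl N-[(1S,3S,4R,5S,6S,7S,8S)-7,8-epoxy-1,4,6-trihydroxy-9-oxobicyclo[3.3.1]nonan-3-yl]carbamate | C=CCOC(=O)N[C@H]1C[C@@]2(O)C(=O)[C@H]([C@H](O)[C@@H]3O[C@@H]32)[C@H]1O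
F10 | step 16 | (1S,3S,4R,5S,6S,7S,8S)-3-amino-7,8-epoxy-1,4,6-trihydroxybicyclo[3.3.1]nonan-9-one | N[C@H]1C[C@@]2(O)C(=O)[C@H]([C@H](O)[C@@H]3O[C@@H]32)[C@H]1O
F11 | step 1 | tert-butyl (S)-2,2-dimethyl-4-[2-(phenylsulfonyl)acetyl]oxazolidine-3-carboxylate | CC1(C)OC[C@@H](C(=O)CS(=O)(=O)c2ccccc2)N1C(=O)OC(C)(C)C
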